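**Retrosynthetic overview**
1. Target ⇒ macrocyclic 8,14‑diol 31 (15‑O‑PMB) by late acetylation, C8 acylation, C15 oxidation and desilylation.
2. 31 ⇒ seco alkyl iodide / Z‑alkenyl bromide 28: the 10‑membered carbocycle is closed last, at C3–C4, by an intramolecular Pd‑catalysed C(sp3)–C(sp2) Negishi coupling.
3. 28 ⇒ butenolide bromide 12 + lactol 26 by a zinc Barbier allylation (C7–C8), which sets C7 and C8 from C6 and unveils the α‑methylene lactone.
4. 12 ⇒ (S)‑enynol 6 (Sharpless kinetic resolution), Red‑Al/NBS (Z‑alkenyl bromide) and butenolide RCM; 26 ⇒ E‑selective Wittig reaction of a maleic anhydride‑derived ylide.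
5. Ring order: butenolide (RCM), kept as the 6,12‑lactone through the Barbier step, then the 10‑membered carbocycle (Negishi).

Assumption: C1–C15 are germacranolide locants (C6 lactone O–CH, C7 ring fusion, C8 acyloxy CH, C14 on C10, C15 on C4, C11=C13 exo‑methylene, C12 lactone C=O); the target is (6R,7R,8S), 6,7‑trans‑lactone, both ring olefins ring‑cis.

**Route**

Step 1
Reactants: 1 propargyl alcohol
Product: 2 4-methoxybenzyl propargyl ether
Conditions: NaH, PMBCl, TBAI (cat.), THF/DMF, 0 °C→rt
Reagents that add atoms: 4-methoxybenzyl chloride, COc1ccc(CCl)cc1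
Why: Williamson etherification of the primary alkoxide protects the future C15 oxygen; no stereocentre is involved.

Step 2
Reactants: 2 4-methoxybenzyl propargyl ether; 3 acrolein
Product: 5 rac-6-(4-methoxybenzyloxy)hex-1-en-4-yn-3-ol, via lithium acetylide 4 (not isolated)
Conditions: n-BuLi, THF, −78 °C; then 3, −78 °C; sat. aq. NH4Cl
Reagents that add atoms: none
Why: Acetylide 1,2-addition to acrolein joins C5 to C6 and gives the racemic vinyl alkynyl carbinol.

Step 3
Reactants: 5 rac-6-(4-methoxybenzyloxy)hex-1-en-4-yn-3-ol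
Product: 6 (S)-6-(4-methoxybenzyloxy)hex-1-en-4-yn-3-ol
Conditions: Ti(OiPr)4 (15 mol%), L-(+)-DIPT (18 mol%), TBHP (0.6 equiv), 4 Å MS, CH2Cl2, −20 °C
Reagents that add atoms: none
Why: Sharpless kinetic resolution, in which L-(+)-DIPT epoxidises the vinyl group of the (R)-enantiomer much faster and leaves (S)-6 (future C6) in high ee at about 55% conversion.

Step 4
Reactants: 6 (S)-6-(4-methoxybenzyloxy)hex-1-en-4-yn-3-ol
Product: 8 (S,Z)-5-bromo-6-(4-methoxybenzyloxy)hexa-1,4-dien-3-ol, via cyclic alkenylaluminate 7 (not isolated)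
Conditions: Red-Al, THF, −20→0 °C; then NBS, −78 °C; Rochelle salt
Reagents that add atoms: N-bromosuccinimide, O=C1CCC(=O)N1Br
Why: Hydroxyl-directed trans-hydroalumination puts Al on the distal alkyne carbon (C4) in a five-membered oxaaluminacycle, and bromodealumination with retention gives the Z-alkenyl bromide (Br cis to C6), which fixes the later C4=C5 geometry.

Step 5
Reactants: 8 (S,Z)-5-bromo-6-(4-methoxybenzyloxy)hexa-1,4-dien-3-ol; 9 2-(bromomethyl)acrylic acid
Product: 11 (S,Z)-5-bromo-6-(4-methoxybenzyloxy)hexa-1,4-dien-3-yl 2-(bromomethyl)acrylate, via 2-(bromomethyl)acryloyl chloride 10 (not isolated)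
Conditions: 9, (COCl)2, DMF (cat.), CH2Cl2, 0 °C; then 8, 2,6-lutidine, −40→0 °C
Reagents that add atoms: none
Why: Acylation of the secondary alcohol by the acid chloride, with hindered 2,6-lutidine chosen to avoid SN2' attack on the bromomethyl acrylate; C6 is untouched.

Step 6
Reactants: 11 (S,Z)-5-bromo-6-(4-methoxybenzyloxy)hexa-1,4-dien-3-yl 2-(bromomethyl)acrylate
Product: 12 (S)-3-(bromomethyl)-5-[(Z)-2-bromo-3-(4-methoxybenzyloxy)prop-1-enyl]furan-2(5H)-one
Conditions: Grubbs II (5 mol%), toluene, 80 °C, 10 mM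
Reagents that add atoms: none
Why: Ring-closing metathesis between the vinyl group and the acrylate forms the butenolide (C7=C11) while the trisubstituted bromoalkene is inert; the stereocentre is not involved.

Step 7
Reactants: 13 methyl 2-(hydroxymethyl)acrylate
Product: 14 methyl 2-[(tert-butyldimethylsilyloxy)methyl]acrylate
Conditions: TBSCl, imidazole, CH2Cl2, 0 °C→rt
Reagents that add atoms: tert-butyldimethylsilyl chloride, CC(C)(C)[Si](C)(C)Cl
Why: Silylation of the primary alcohol protects the side-chain hydroxyl until the last step.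

Step 8
Reactants: 14 methyl 2-[(tert-butyldimethylsilyloxy)methyl]acrylate
Product: 15 2-[(tert-butyldimethylsilyloxy)methyl]acrylic acid
Conditions: LiOH, THF/H2O, 0 °C; then cold dil. HCl to pH 4
Reagents that add atoms: lithium hydroxide, [Li+].[OH-] (supplies the carboxyl OH oxygen)
Why: Ester saponification; the primary TBS ether survives brief acidification to pH 4.

Step 9
Reactants: 16 propane-1,3-diol
Product: 17 3-(tert-butyldimethylsilyloxy)propan-1-ol
Conditions: NaH (1.0 equiv), THF; then TBSCl (1.0 equiv), rt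
Reagents that add atoms: tert-butyldimethylsilyl chloride, CC(C)(C)[Si](C)(C)Cl
Why: Monosilylation of the symmetrical diol through its sparingly soluble monosodium alkoxide (McDougal protocol).

Step 10
Reactants: 17 3-(tert-butyldimethylsilyloxy)propan-1-ol
Product: 18 3-(tert-butyldimethylsilyloxy)propanal
Conditions: TEMPO (10 mol%), PhI(OAc)2, CH2Cl2, rt
Reagents that add atoms: none
Why: TEMPO/BAIB oxidation of the primary alcohol stops at the aldehyde (future C1–C3) and tolerates the silyl ether.

Step 11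
Reactants: 19 maleic anhydride
Product: 20 3-(triphenylphosphoranylidene)oxolane-2,5-dione
Conditions: PPh3, acetone, rt
Reagents that add atoms: triphenylphosphine, c1ccc(cc1)P(c1ccccc1)c1ccccc1
Why: Conjugate addition of PPh3 to maleic anhydride followed by proton shift gives the stabilised ylide that carries C8, C9, C10 and C14.

Step 12
Reactants: 20 3-(triphenylphosphoranylidene)oxolane-2,5-dione; 18 3-(tert-butyldimethylsilyloxy)propanal
Product: 22 (E)-5-(tert-butyldimethylsilyloxy)-2-(2-methoxy-2-oxoethyl)pent-2-enoic acid, via half-ester ylide 21 (not isolated)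
Conditions: MeOH, rt; then 18, CH2Cl2, rt
Reagents that add atoms: methanol, CO
Why: Methanol opens the anhydride at the non-ylidic carbonyl and the stabilised ylide then undergoes an E-selective Wittig olefination, which sets the C1=C10 geometry (C9 cis to C2) and differentiates C14 (acid) from C8 (ester).

Step 13
Reactants: 22 (E)-5-(tert-butyldimethylsilyloxy)-2-(2-methoxy-2-oxoethyl)pent-2-enoic acid
Product: 24 (E)-4-(3-hydroxypropylidene)oxolan-2-one, via hydroxy ester 23 (not isolated)
Conditions: BH3·SMe2, THF, −10→0 °C; MeOH; then 1 M HCl, THF, rt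
Reagents that add atoms: none
Why: Borane reduces the free carboxylic acid chemoselectively beside the ester, and aqueous acid then removes the TBS group and closes the γ-lactone (C14–O ring oxygen, C8 carbonyl) without touching the olefin geometry.

Step 14
Reactants: 24 (E)-4-(3-hydroxypropylidene)oxolan-2-one
Product: 25 (E)-4-(3-iodopropylidene)oxolan-2-one
Conditions: I2, PPh3, imidazole, CH2Cl2, 0 °C
Reagents that add atoms: iodine, II
Why: Appel-type (Garegg–Samuelsson) iodination converts the primary alcohol into the C3 iodide needed for zinc insertion.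

Step 15
Reactants: 25 (E)-4-(3-iodopropylidene)oxolan-2-one
Product: 26 (E)-4-(3-iodopropylidene)oxolan-2-ol
Conditions: DIBAL-H (1.1 equiv), CH2Cl2, −78 °C; Rochelle salt
Reagents that add atoms: none
Why: Half-reduction of the lactone at −78 °C gives the lactol, a masked C8 aldehyde with the C14 hydroxyl internally protected; it is used at once because acid would aromatise it to a furan.

Step 16
Reactants: 12 (S)-3-(bromomethyl)-5-[(Z)-2-bromo-3-(4-methoxybenzyloxy)prop-1-enyl]furan-2(5H)-one; 26 (E)-4-(3-iodopropylidene)oxolan-2-ol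
Product: 27 (4R,5S)-5-[(Z)-2-bromo-3-(4-methoxybenzyloxy)prop-1-enyl]-4-[(1S,3E)-1-hydroxy-3-(hydroxymethyl)-6-iodohex-3-enyl]-3-methylideneoxolan-2-one
Conditions: Zn dust, THF/sat. aq. NH4Cl (4:1), 0 °C→rt
Reagents that add atoms: none
Why: Zinc Barbier 2-(alkoxycarbonyl)allylation in which the allylzinc from 12 attacks through its γ-carbon (C7) anti to the C6 substituent (6,7-trans) in a chair Zimmerman–Traxler transition state with the aldehyde chain equatorial (7,8-anti, as in the target), setting C7 and C8 and forming the α-methylene lactone; the alkenyl bromide and alkyl iodide are inert to zinc dust here.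

Step 17
Reactants: 27 Barbier diol
Product: 28 8,14-bis(triethylsilyl) ether of 27
Conditions: TESOTf, 2,6-lutidine, CH2Cl2, −78 °C
Reagents that add atoms: triethylsilyl trifluoromethanesulfonate, CC[Si](CC)(CC)OS(=O)(=O)C(F)(F)F
Why: Silylation of both hydroxyls removes acidic protons before the organozinc step and avoids an allylic ester at C14 that Pd(0) would ionise.

Step 18
Reactants: 28 8,14-bis(triethylsilyl) ether of 27
Product: 30 8,14-bis-O-triethylsilyl-15-O-(4-methoxybenzyl) macrocyclic lactone (10-membered ring closed at C3–C4), via alkylzinc iodide 29 (not isolated)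
Conditions: Zn dust (activated), LiCl, THF, 30 °C; then syringe-pump addition (12 h) to PdCl2(DPEphos) (10 mol%), THF/NMP, 45 °C, 2 mM
Reagents that add atoms: none
Why: Proposed new method: a macrocyclising intramolecular alkyl–alkenyl Negishi coupling in which zinc inserts only into the C(sp3)–I bond (the C(sp2)–Br bond is inert), Pd(0) adds to the Z-alkenyl bromide with retention, and slow addition favours intramolecular Zn→Pd transmetalation and reductive elimination from an 11-membered palladacycle pre-organised by the two ring-cis olefins and the trans-lactone, while the chelating wide-bite-angle ligand and halide-rich medium keep Pd saturated and so disfavour 5-exo Heck insertion into C11=C13; the closest known reactions are intermolecular alkyl–alkenyl Negishi couplings with RZnI·LiCl and B-alkyl Suzuki macrocyclisations, neither shown for a 10-membered germacranolide ring.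

Step 19
Reactants: 30 bis-TES macrocycle
Product: 31 macrocyclic 8,14-diol (15-O-PMB)
Conditions: PPTS, MeOH/CH2Cl2, 0 °C→rt
Reagents that add atoms: none
Why: Acid-catalysed methanolysis removes both TES ethers while the PMB ether, lactone and olefins are stable.

Step 20
Reactants: 31 macrocyclic 8,14-diol
Product: 32 14-O-acetyl 8-ol (15-O-PMB)
Conditions: AcCl (1.05 equiv), 2,4,6-collidine, CH2Cl2, −78 °C
Reagents that add atoms: acetyl chloride, CC(=O)Cl
Why: Selective acetylation of the primary allylic C14 hydroxyl over the hindered secondary C8 hydroxyl under weakly basic, low-temperature conditions that do not provoke translactonisation.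

Step 21
Reactants: 32 14-O-acetyl 8-ol; 15 2-[(tert-butyldimethylsilyloxy)methyl]acrylic acid
Product: 33 8-O-{2-[(tert-butyldimethylsilyloxy)methyl]acryloyl} 14-acetate 15-O-PMB macrocycle
Conditions: DCC, DMAP (cat.), CH2Cl2, 0 °C→rt
Reagents that add atoms: none
Why: Steglich esterification of the C8 hydroxyl with retention at C8 installs the protected side chain.

Step 22
Reactants: 33 side-chain ester
Product: 34 15-alcohol
Conditions: DDQ, CH2Cl2/pH 7 buffer, 0 °C
Reagents that add atoms: none
Why: Oxidative PMB cleavage frees only the C15 allylic alcohol; the TBS ether, acetate and Michael acceptors are unaffected.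

Step 23
Reactants: 34 15-alcohol
Product: 35 15-aldehyde (side chain still TBS-protected)
Conditions: MnO2, CH2Cl2, rt
Reagents that add atoms: none
Why: Neutral allylic oxidation gives the enal with the C4=C5 geometry unchanged (CHO trans to C6, the stable enal geometry); the side-chain allylic alcohol is still silylated and cannot compete.

Step 24
Reactants: 35 15-aldehyde TBS ether
Product: 36 target CNP0198933.2
Conditions: HF·pyridine, pyridine/THF, 0 °C→rt
Reagents that add atoms: none
Why: Buffered fluoride desilylation frees the side-chain hydroxyl without affecting the enal, allylic acetate or α-methylene lactone.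

**Compound list**
1 | propargyl alcohol (prop-2-yn-1-ol) | C#CCO | starting material
2 | 4-methoxybenzyl propargyl ether | C#CCOCc1ccc(OC)cc1 | intermediate
3 | acrolein | C=CC=O | starting material
4 | lithium acetylide of 2 | [Li]C#CCOCc1ccc(OC)cc1 | intermediate
5 | rac-6-(4-methoxybenzyloxy)hex-1-en-4-yn-3-ol | C=CC(O)C#CCOCc1ccc(OC)cc1 | intermediate
6 | (S)-6-(4-methoxybenzyloxy)hex-1-en-4-yn-3-ol | C=C[C@H](O)C#CCOCc1ccc(OC)cc1 | intermediate
7 | sodium (S)-2,2-bis(2-methoxyethoxy)-3-[(4-methoxybenzyloxy)methyl]-5-vinyl-2,5-dihydro-1,2-oxaaluminol-2-uide | [Na+].COCCO[Al-]1(OCCOC)O[C@@H](C=C)C=C1COCc1ccc(OC)cc1 | intermediate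
8 | (S,Z)-5-bromo-6-(4-methoxybenzyloxy)hexa-1,4-dien-3-ol | C=C[C@H](O)/C=C(\Br)COCc1ccc(OC)cc1 | intermediate
9 | 2-(bromomethyl)acrylic acid | OC(=O)C(=C)CBr | starting material
10 | 2-(bromomethyl)acryloyl chloride | ClC(=O)C(=C)CBr | intermediate
11 | (S,Z)-5-bromo-6-(4-methoxybenzyloxy)hexa-1,4-dien-3-yl 2-(bromomethyl)acrylate | C=C(CBr)C(=O)O[C@@H](C=C)/C=C(\Br)COCc1ccc(OC)cc1 | intermediate
12 | (S)-3-(bromomethyl)-5-[(Z)-2-bromo-3-(4-methoxybenzyloxy)prop-1-enyl]furan-2(5H)-one | BrCC1=C[C@@H](/C=C(\Br)COCc2ccc(OC)cc2)OC1=O | intermediate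
13 | methyl 2-(hydroxymethyl)acrylate | C=C(CO)C(=O)OC | starting material
14 | methyl 2-[(tert-butyldimethylsilyloxy)methyl]acrylate | C=C(CO[Si](C)(C)C(C)(C)C)C(=O)OC | intermediate
15 | 2-[(tert-butyldimethylsilyloxy)methyl]acrylic acid | C=C(CO[Si](C)(C)C(C)(C)C)C(=O)O | intermediate
16 | propane-1,3-diol | OCCCO | starting material
17 | 3-(tert-butyldimethylsilyloxy)propan-1-ol | OCCCO[Si](C)(C)C(C)(C)C | intermediate
18 | 3-(tert-butyldimethylsilyloxy)propanal | O=CCCO[Si](C)(C)C(C)(C)C | intermediate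
19 | maleic anhydride | O=C1OC(=O)C=C1 | starting material
20 | 3-(triphenylphosphoranylidene)oxolane-2,5-dione | O=C1CC(=P(c2ccccc2)(c2ccccc2)c2ccccc2)C(=O)O1 | intermediate
21 | 4-methoxy-4-oxo-2-(triphenylphosphoranylidene)butanoic acid | COC(=O)CC(C(=O)O)=P(c1ccccc1)(c1ccccc1)c1ccccc1 | intermediate
22 | (E)-5-(tert-butyldimethylsilyloxy)-2-(2-methoxy-2-oxoethyl)pent-2-enoic acid | COC(=O)C/C(C(=O)O)=C\CCO[Si](C)(C)C(C)(C)C | intermediate
23 | methyl (E)-6-(tert-butyldimethylsilyloxy)-3-(hydroxymethyl)hex-3-enoate | COC(=O)C/C(CO)=C\CCO[Si](C)(C)C(C)(C)C | intermediate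
24 | (E)-4-(3-hydroxypropylidene)oxolan-2-one | O=C1C/C(=C\CCO)CO1 | intermediate
25 | (E)-4-(3-iodopropylidene)oxolan-2-one | O=C1C/C(=C\CCI)CO1 | intermediate
26 | (E)-4-(3-iodopropylidene)oxolan-2-ol (anomer mixture) | OC1C/C(=C\CCI)CO1 | intermediate
27 | (4R,5S)-5-[(Z)-2-bromo-3-(4-methoxybenzyloxy)prop-1-enyl]-4-[(1S,3E)-1-hydroxy-3-(hydroxymethyl)-6-iodohex-3-enyl]-3-methylideneoxolan-2-one | OC/C(=C/CCI)C[C@H](O)[C@H]1C(=C)C(=O)O[C@@H]1/C=C(\Br)COCc1ccc(OC)cc1 | intermediate
28 | 8,14-bis(triethylsilyl) ether of 27 (same spatial arrangement) | CC[Si](CC)(CC)OC/C(=C/CCI)C[C@H](O[Si](CC)(CC)CC)[C@H]1C(=C)C(=O)O[C@@H]1/C=C(\Br)COCc1ccc(OC)cc1 | intermediate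
29 | alkylzinc iodide of 28 (C3–ZnI) | CC[Si](CC)(CC)OC/C(=C/CC[Zn]I)C[C@H](O[Si](CC)(CC)CC)[C@H]1C(=C)C(=O)O[C@@H]1/C=C(\Br)COCc1ccc(OC)cc1 | intermediate
30 | 8,14-bis-O-triethylsilyl-15-O-(4-methoxybenzyl) germacra-1(10),4,11(13)-trien-6,12-olide; both ring olefins ring-cis (1(10)E,4E), 6,7-trans-lactone, (6R,7S,8S) by CIP, spatially as the target | CC[Si](CC)(CC)O[C@H]1C/C(CO[Si](CC)(CC)CC)=C\CC/C(COCc3ccc(OC)cc3)=C\[C@H]2OC(=O)C(=C)[C@H]12 | intermediate
31 | 8,14-dihydroxy-15-O-(4-methoxybenzyl) macrocyclic lactone, (6R,7R,8S) | O[C@H]1C/C(CO)=C\CC/C(COCc3ccc(OC)cc3)=C\[C@H]2OC(=O)C(=C)[C@H]12 | intermediate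
32 | 14-acetoxy-8-hydroxy-15-O-(4-methoxybenzyl) macrocyclic lactone, (6R,7R,8S) | O[C@H]1C/C(COC(C)=O)=C\CC/C(COCc3ccc(OC)cc3)=C\[C@H]2OC(=O)C(=C)[C@H]12 | intermediate
33 | 14-acetoxy-8-O-{2-[(tert-butyldimethylsilyloxy)methyl]acryloyl}-15-O-(4-methoxybenzyl) macrocyclic lactone, (6R,7R,8S) | C=C(CO[Si](C)(C)C(C)(C)C)C(=O)O[C@H]1C/C(COC(C)=O)=C\CC/C(COCc3ccc(OC)cc3)=C\[C@H]2OC(=O)C(=C)[C@H]12 | intermediate
34 | 15-hydroxy analogue of 33 | C=C(CO[Si](C)(C)C(C)(C)C)C(=O)O[C@H]1C/C(COC(C)=O)=C\CC/C(CO)=C\[C@H]2OC(=O)C(=C)[C@H]12 | intermediate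
35 | 15-aldehyde, side chain O-TBS | C=C(CO[Si](C)(C)C(C)(C)C)C(=O)O[C@H]1C/C(COC(C)=O)=C\CC/C(C=O)=C\[C@H]2OC(=O)C(=C)[C@H]12 | intermediate
36 | CNP0198933.2: (6R,7R,8S)-14-acetoxy-8-[2-(hydroxymethyl)acryloyloxy]-15-oxogermacra-1(10),4,11(13)-trien-6,12-olide, both ring olefins ring-cis | C=C(CO)C(=O)O[C@H]1C/C(COC(C)=O)=C\CC/C(C=O)=C\[C@H]2OC(=O)C(=C)[C@H]12 | target

**Step count**
Total: 24 steps. Longest linear sequence: 15 steps (1–6 then 16–24; the branch 9, 10, 12–15 then 16–24 is equally long).

**Steps most likely to fail**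

Step 18 (the new macrocyclising Negishi coupling). The risks are oligomerisation, protodezincation, 5-exo Heck insertion of the alkenyl–Pd into C11=C13, and Pd(0) ionisation of the allylic lactone. The fallback uses only known reactions and reverses the order of the two C–C bond formations; it sets out from 26 and 8. Lactol 26 is converted (MeOH, PPTS, 0 °C) into its methyl acetal (E)-4-(3-iodopropylidene)-2-methoxyoxolane F1. Zinc insertion (Zn, LiCl, THF) gives the alkylzinc iodide F2. An ordinary intermolecular Negishi coupling of F2 with alkenyl bromide 8 (PdCl2(DPEphos), THF, 40 °C) gives the dienol acetal F3. Acylation with 10 (2,6-lutidine) gives the 2-(bromomethyl)acrylate F4, and RCM (Grubbs II) gives the butenolide bromide F5. Mild acetal hydrolysis (AcOH/THF/H2O) gives the bromo-lactol F6. A high-dilution intramolecular Zn (or CrCl2) Barbier/NHK allylation, the established way of closing germacranolide rings at the lactone carbons, then forms C7–C8 and comes back to the route at 31. In this variant C7 and C8 arise under macrocyclic substrate control, so their configuration must be checked by NOE and against 31.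

Step 16 (Barbier union). The risks are sluggish opening or aromatisation of the lactol and an eroded 7,8-diastereoselectivity caused by the free γ-hydroxyl. The fallback sets out from 12. Pd-catalysed borylation (B2pin2, Pd2(dba)3, THF, rt; the allylic C–Br reacts far faster than the alkenyl C–Br) gives the isolable allylboronate (S)-5-[(Z)-2-bromo-3-(4-methoxybenzyloxy)prop-1-enyl]-3-[(pinacolatoboryl)methyl]furan-2(5H)-one F7. Thermal Hall-type allylboration of 26 (toluene, 60 °C) runs through a closed chair transition state, so the E-disposed γ-substituent gives 7,8-anti and attack is anti to the C6 substituent. Aqueous work-up returns to the route at 27.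

Step 6 (RCM of the 2-(bromomethyl)acrylate). The risks are catalyst decomposition by the allylic bromide and slow closure to the trisubstituted butenolide. The fallback sets out from 8 and 15 and introduces the bromide only after ring formation. DCC/DMAP esterification gives the silyloxymethyl acrylate (S,Z)-5-bromo-6-(4-methoxybenzyloxy)hexa-1,4-dien-3-yl 2-[(tert-butyldimethylsilyloxy)methyl]acrylate F8. RCM (Grubbs II, toluene, 80 °C) gives the silyloxymethyl butenolide F9. HF·pyridine gives the hydroxymethyl butenolide F10. Appel bromination (CBr4, PPh3, 0 °C) comes back to the route at 12.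

**Further compounds**
F1 | step 18 | (E)-4-(3-iodopropylidene)-2-methoxyoxolane | COC1C/C(=C\CCI)CO1
F2 | step 18 | alkylzinc iodide of F1 | COC1C/C(=C\CC[Zn]I)CO1
F3 | step 18 | (3S,4E)-5-[(4-methoxybenzyloxy)methyl]-8-[(E)-5-methoxyoxolan-3-ylidene]octa-1,4-dien-3-ol (8 with Br replaced by the C3–C1 chain, C3 cis to C6) | C=C[C@H](O)/C=C(COCc1ccc(OC)cc1)\CC/C=C1\CC(OC)OC1
F4 | step 18 | 2-(bromomethyl)acrylate ester of F3 | C=C(CBr)C(=O)O[C@@H](C=C)/C=C(COCc1ccc(OC)cc1)\CC/C=C1\CC(OC)OC1
F5 | step 18 | 3-(bromomethyl)butenolide from F4 (methyl acetal) | BrCC1=C[C@@H](/C=C(COCc2ccc(OC)cc2)\CC/C=C2\CC(OC)OC2)OC1=O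
F6 | step 18 | 3-(bromomethyl)butenolide lactol from F5 | BrCC1=C[C@@H](/C=C(COCc2ccc(OC)cc2)\CC/C=C2\CC(O)OC2)OC1=O
F7 | step 16 | (S)-5-[(Z)-2-bromo-3-(4-methoxybenzyloxy)prop-1-enyl]-3-[(4,4,5,5-tetramethyl-1,3,2-dioxaborolan-2-yl)methyl]furan-2(5H)-one | CC1(C)OB(CC2=C[C@@H](/C=C(\Br)COCc3ccc(OC)cc3)OC2=O)OC1(C)C
F8 | step 6 | (S,Z)-5-bromo-6-(4-methoxybenzyloxy)hexa-1,4-dien-3-yl 2-[(tert-butyldimethylsilyloxy)methyl]acrylate | C=C(CO[Si](C)(C)C(C)(C)C)C(=O)O[C@@H](C=C)/C=C(\Br)COCc1ccc(OC)cc1
F9 | step 6 | (S)-5-[(Z)-2-bromo-3-(4-methoxybenzyloxy)prop-1-enyl]-3-[(tert-butyldimethylsilyloxy)methyl]furan-2(5H)-one | CC(C)(C)[Si](C)(C)OCC1=C[C@@H](/C=C(\Br)COCc2ccc(OC)cc2)OC1=O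
F10 | step 6 | (S)-5-[(Z)-2-bromo-3-(4-methoxybenzyloxy)prop-1-enyl]-3-(hydroxymethyl)furan-2(5H)-one | OCC1=C[C@@H](/C=C(\Br)COCc2ccc(OC)cc2)OC1=O
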